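**Retrosynthetic overview**

1. Last disconnection at the ArC–CH2 bond: conjugate Friedel–Crafts addition of acylphloroglucinol 12 to the 2-methylidene-1,3-dione 15, which is released by selenoxide syn-elimination from selenide 13 (step 8, no protecting groups).
2. Enabling feature: in the left ring, C2 lies between the ring carbonyls C1 and C3 and its methyl group carries the only β-hydrogens, so a C2–Se bond converts cleanly into the exocyclic C2=CH2 electrophile; the right ring has exactly one unsubstituted carbon, flanked by two OH groups.
3. C4 is stereogenic only because C2 bears CH2Ar and C6 bears CH3; it is therefore created by desymmetrising the Cs-symmetric 2,6-dimethyl compound 10 (catalytic enantioselective selenenylation of one of two enantiotopic enol carbons, step 7).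
4. 10 comes from a para-Claisen (Claisen–Cope) rearrangement of a 4-O-prenyl ether, which delivers prenyl to the isobutyryl-bearing carbon and dearomatises the ring (step 5).
5. No ring is constructed: both six-membered carbocycles derive from phloroglucinol through the common ketone 3.

Key step: step 8

Remark: the left ring is written in the tautomer of the target SMILES (its keto/enol forms interconvert freely). Left-ring numbering: C1 ring C=O, C2 bridge-bearing carbon, C4 quaternary carbon, C6 C-methyl carbon. CIP descriptors at C4 refer to the tautomers drawn.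

**Route**

Step 1
Reactants: 1 phloroglucinol; 2 isobutyryl chloride
Product: 3 2-methyl-1-(2,4,6-trihydroxyphenyl)propan-1-one (phlorisobutyrophenone)
Conditions: AlCl3 (3.5 equiv), PhNO2/CH2Cl2, 0 → 50 °C; aq. HCl work-up
Reagents that add atoms: none
Why: Friedel–Crafts C-acylation of the symmetric triol should stop at the mono-ketone, because the chelated acyl group deactivates the ring toward a second acylation.

Step 2
Reactants: 3 phlorisobutyrophenone
Product: 4 1-(2,4,6-trihydroxy-3,5-dimethylphenyl)-2-methylpropan-1-one
Conditions: NaOMe (3 equiv), MeI (2.0 equiv, slow addition), MeOH, 0 °C → rt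
Reagents that add atoms: iodomethane, CI
Why: C-methylation of the ambident phloroglucinolate in protic medium (a known alkylation of acylphloroglucinols) takes place at the two free ring carbons, and limiting MeI to two equivalents should hold the reaction before the dearomatising third methylation.

Step 3
Reactants: 4 3,5-dimethylphlorisobutyrophenone; 5 3-methylbut-2-en-1-ol (prenol)
Product: 6 1-[2,6-dihydroxy-3,5-dimethyl-4-(3-methylbut-2-en-1-yloxy)phenyl]-2-methylpropan-1-one
Conditions: PPh3, DIAD, THF, 0 °C → rt
Reagents that add atoms: none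
Why: Mitsunobu etherification should select the 4-OH (para to the ketone, most acidic, not hydrogen-bonded to the carbonyl) and gives O- rather than C-prenylation.

Step 4
Reactants: 6 4-O-prenyl ether
Product: 7 1-[2,6-bis(tert-butyldimethylsilyloxy)-3,5-dimethyl-4-(3-methylbut-2-en-1-yloxy)phenyl]-2-methylpropan-1-one
Conditions: TBSOTf (2.5 equiv), 2,6-lutidine, CH2Cl2, 0 °C → rt
Reagents that add atoms: tert-butyldimethylsilyl trifluoromethanesulfonate, CC(C)(C)[Si](C)(C)OS(=O)(=O)C(F)(F)F
Why: O-silylation of the two chelated phenols with the silyl triflate locks both oxygens, so that after the Claisen shift no tautomer exists that could relay the allyl group anywhere but to the para carbon.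

Step 5
Reactants: 7 bis-TBS prenyl ether
Product: 10 3,5-dihydroxy-2,6-dimethyl-4-(2-methylpropanoyl)-4-(3-methylbut-2-en-1-yl)cyclohexa-2,5-dien-1-one, via ortho-dienone 8 (not isolated), via bis-silyl para-dienone 9 (not isolated)
Conditions: PhNEt2, 185 °C, sealed tube; then TBAF, AcOH, THF, 0 °C
Reagents that add atoms: none
Why: para-Claisen rearrangement: the aromatic Claisen [3,3] shift to a methyl-blocked ortho carbon gives dienone 8, whose only all-carbon 1,5-diene relays the allyl unit by a Cope [3,3] shift to the para, isobutyryl-bearing carbon with return of the linear prenyl group, and buffered fluoride then cleaves the two vinylogous silyl esters of 9 to the vinylogous acid 10, which is Cs-symmetric and therefore achiral.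

Step 6
Reactants: 3 phlorisobutyrophenone; 11 1-bromo-3-methylbut-2-ene (prenyl bromide)
Product: 12 2-methyl-1-[2,4,6-trihydroxy-3-(3-methylbut-2-en-1-yl)phenyl]propan-1-one
Conditions: 10% aq. KOH, prenyl bromide (1.0 equiv), 0 °C → rt
Reagents that add atoms: none
Why: C-prenylation of the phloroglucinolate in water (the classical alkylation of acylphloroglucinols) occurs at a free ring carbon with rearomatisation, and one equivalent of bromide should limit diprenylation.

Step 7
Reactants: 10 symmetric 2,6-dimethyl vinylogous acid
Product: 13 (4R)-5-hydroxy-2,6-dimethyl-4-(2-methylpropanoyl)-4-(3-methylbut-2-en-1-yl)-2-(phenylselanyl)cyclohex-5-ene-1,3-dione (either C-2 epimer)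
Conditions: N-(phenylseleno)phthalimide (1.0 equiv), quinine- or quinidine-derived bifunctional squaramide (10 mol %), toluene, −40 °C, dark
Reagents that add atoms: N-(phenylseleno)phthalimide, O=C1c2ccccc2C(=O)N1[Se]c1ccccc1
Why: Proposed new method: the acidic substrate protonates the catalyst's quinuclidine and ion-pairs with it, while the squaramide N–H groups hold the C4 isobutyryl C=O and the neighbouring ring oxygen, a two-point contact that is diastereomeric for the O3 and O5 arms, so the selenium electrophile should be delivered to one of the two enantiotopic enol carbons (C2, not C6) and C4 becomes stereogenic; the closest known reaction types are organocatalytic enantioselective α-sulfenylation/selenenylation of 1,3-dicarbonyl compounds with N-chalcogeno imides and catalytic desymmetrisation of 2,2-disubstituted cyclic 1,3-diones; which pseudoenantiomeric catalyst gives the (4R) series must be found by screening, and the configuration at C2 is irrelevant because step 8 erases it.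

Step 8
Reactants: 13 (4R)-selenide; 12 prenylated phlorisobutyrophenone
Product: 16 (4S)-3,5-dihydroxy-6-methyl-4-(2-methylpropanoyl)-4-(3-methylbut-2-en-1-yl)-2-{[2,4,6-trihydroxy-3-(2-methylpropanoyl)-5-(3-methylbut-2-en-1-yl)phenyl]methyl}cyclohexa-2,5-dien-1-one (target), via selenoxide 14 (not isolated), via methylidene trione 15 (not isolated)
Conditions: mCPBA (1.0 equiv), CH2Cl2, −78 °C, 20 min; then 12 (1.3 equiv, in THF), i-Pr2NH (2 equiv), −78 → 0 °C
Reagents that add atoms: none
Why: mCPBA oxidises selenium at −78 °C far faster than it epoxidises trisubstituted alkenes, and on warming selenoxide 14 undergoes syn-elimination toward the C2 methyl group, the only site with β-hydrogens because C1 and C3 are carbonyl carbons, which unmasks the 2-methylidene-1,3-dione 15 (a quinone-methide-like cross-conjugated trienone) below 0 °C. Phloroglucinol 12 then adds through its single unsubstituted ring carbon to the exocyclic CH2 (conjugate Friedel–Crafts/Michael addition), and tautomerisation restores the aromatic ring and the vinylogous acid of the left ring. The closest known reaction types are the selenoxide route to 2-alkylidene-1,3-diones and the union of acylphloroglucinols with methylene-trione electrophiles that is the standard entry to methylene-bridged phloroglucinol dimers. No ring is closed and no stereocentre is created: C4 is quaternary and non-enolisable, so the configuration from step 7 is carried through unchanged (the descriptor changes from R to S only because the CIP ranking of the ring arms changes), and C2 becomes sp2. The step needs cross- over self-coupling, C- over O-alkylation and tolerance of three prenyl groups and five free OH groups: self-coupling of 15 would have to build a quaternary centre at its substituted enol carbon whereas 12 offers one rearomatisable ring carbon, O-adducts revert by retro-oxa-Michael reaction whereas the C–C bond is irreversible, the peracid is consumed before 12 enters the flask, and i-Pr2NH intercepts benzeneselenenic acid before it can add to alkenes or arene.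

**Compound list**

1 | phloroglucinol (benzene-1,3,5-triol) | Oc1cc(O)cc(O)c1 | starting material
2 | isobutyryl chloride | CC(C)C(=O)Cl | starting material
3 | 2-methyl-1-(2,4,6-trihydroxyphenyl)propan-1-one | CC(C)C(=O)c1c(O)cc(O)cc1O | intermediate
4 | 1-(2,4,6-trihydroxy-3,5-dimethylphenyl)-2-methylpropan-1-one | CC(C)C(=O)c1c(O)c(C)c(O)c(C)c1O | intermediate
5 | 3-methylbut-2-en-1-ol (prenol) | CC(C)=CCO | starting material
6 | 1-[2,6-dihydroxy-3,5-dimethyl-4-(3-methylbut-2-en-1-yloxy)phenyl]-2-methylpropan-1-one | CC(C)C(=O)c1c(O)c(C)c(OCC=C(C)C)c(C)c1O | intermediate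
7 | 1-[2,6-bis(tert-butyldimethylsilyloxy)-3,5-dimethyl-4-(3-methylbut-2-en-1-yloxy)phenyl]-2-methylpropan-1-one | CC(C)C(=O)c1c(O[Si](C)(C)C(C)(C)C)c(C)c(OCC=C(C)C)c(C)c1O[Si](C)(C)C(C)(C)C | intermediate
8 | racemic 3,5-bis(tert-butyldimethylsilyloxy)-2,6-dimethyl-6-(2-methylbut-3-en-2-yl)-4-(2-methylpropanoyl)cyclohexa-2,4-dien-1-one (ortho-dienone) | CC(C)C(=O)C1=C(O[Si](C)(C)C(C)(C)C)C(C)(C(C)(C)C=C)C(=O)C(C)=C1O[Si](C)(C)C(C)(C)C | intermediate (not isolated)
9 | 3,5-bis(tert-butyldimethylsilyloxy)-2,6-dimethyl-4-(2-methylpropanoyl)-4-(3-methylbut-2-en-1-yl)cyclohexa-2,5-dien-1-one (achiral) | CC(C)C(=O)C1(CC=C(C)C)C(O[Si](C)(C)C(C)(C)C)=C(C)C(=O)C(C)=C1O[Si](C)(C)C(C)(C)C | intermediate (not isolated)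
10 | 3,5-dihydroxy-2,6-dimethyl-4-(2-methylpropanoyl)-4-(3-methylbut-2-en-1-yl)cyclohexa-2,5-dien-1-one (achiral, Cs) | CC(C)C(=O)C1(CC=C(C)C)C(O)=C(C)C(=O)C(C)=C1O | intermediate
11 | 1-bromo-3-methylbut-2-ene (prenyl bromide) | CC(C)=CCBr | starting material
12 | 2-methyl-1-[2,4,6-trihydroxy-3-(3-methylbut-2-en-1-yl)phenyl]propan-1-one | CC(C)=CCc1c(O)cc(O)c(C(=O)C(C)C)c1O | intermediate
13 | (4R)-5-hydroxy-2,6-dimethyl-4-(2-methylpropanoyl)-4-(3-methylbut-2-en-1-yl)-2-(phenylselanyl)cyclohex-5-ene-1,3-dione, C-2 configuration left open | CC1([Se]c2ccccc2)C(=O)[C@@](CC=C(C)C)(C(=O)C(C)C)C(O)=C(C)C1=O | intermediate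
14 | (4R)-5-hydroxy-2,6-dimethyl-4-(2-methylpropanoyl)-4-(3-methylbut-2-en-1-yl)-2-(phenylseleninyl)cyclohex-5-ene-1,3-dione, C-2 and Se configuration left open | CC1([Se](=O)c2ccccc2)C(=O)[C@@](CC=C(C)C)(C(=O)C(C)C)C(O)=C(C)C1=O | intermediate (not isolated)
15 | (4R)-5-hydroxy-6-methyl-2-methylidene-4-(2-methylpropanoyl)-4-(3-methylbut-2-en-1-yl)cyclohex-5-ene-1,3-dione | C=C1C(=O)[C@@](CC=C(C)C)(C(=O)C(C)C)C(O)=C(C)C1=O | intermediate (not isolated)
16 | (4S)-3,5-dihydroxy-6-methyl-4-(2-methylpropanoyl)-4-(3-methylbut-2-en-1-yl)-2-{[2,4,6-trihydroxy-3-(2-methylpropanoyl)-5-(3-methylbut-2-en-1-yl)phenyl]methyl}cyclohexa-2,5-dien-1-one | CC(C)=CCc1c(O)c(CC2=C(O)[C@@](CC=C(C)C)(C(=O)C(C)C)C(O)=C(C)C2=O)c(O)c(C(=O)C(C)C)c1O | target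

**Step count and risks**

Total steps: 8. Longest linear sequence: 7 (steps 1, 2, 3, 4, 5, 7, 8); the right half needs steps 1 and 6 before the union.

Steps most likely to fail:

1. Step 7 (Proposed new method). The catalyst may discriminate poorly between the two enantiotopic enol carbons. Enantiopurity may also erode through selenium transfer between the product and unreacted enolate of 10, and a second selenenylation at C6 may occur. Fallback with known chemistry: from 10, selenenylation with N-(phenylseleno)phthalimide and an achiral base (Et3N, CH2Cl2, −40 °C; the ordinary α-selenenylation of 2-alkyl-1,3-diones) gives the racemic selenide F1. Being a vinylogous acid, it is resolved classically by fractional crystallisation of the 1-phenylethylammonium salt of the (4R)-acid F2 (the amine is used as whichever enantiomer makes this salt crystallise first). Acidification (cold 1 M HCl, EtOAc) returns to the route at 13.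

2. Step 5. The first [3,3] shift must join the dimethyl-substituted allyl terminus to a methyl-bearing ring carbon; it may be too slow, so that thermal cleavage of the prenyl ether or reversal to the ether wins before the Cope relay. Fallback: from 4, Mitsunobu etherification with allyl alcohol gives the 4-O-allyl ether F3, and silylation as in step 4 gives the bis-TBS allyl ether F4. Heating (PhNEt2, 170 °C) leads through the allyl ortho-dienone F5 (not isolated) to the 4-allyl para-dienone F6; the unsubstituted allyl terminus makes both shifts much easier. Olefin cross-metathesis of F6 with 2-methyl-2-butene (second-generation Ru–NHC benzylidene catalyst, CH2Cl2, 40 °C) converts allyl into prenyl and returns to the route at 9, which is desilylated to 10 as in step 5.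

3. Step 8. The methylidene trione may self-condense before the arene captures it, and the electrophilic selenium by-product may be intercepted by the electron-rich arene or the prenyl alkenes. Fallback that separates oxidation from C–C bond formation: from 13, the same oxidation/elimination is run without 12 but with sodium 4-methylbenzenesulfinate (3 equiv, AcOH buffer, added after the peracid is consumed). The sulfinate adds to 15 and gives the crystalline, selenium-free sulfone F7, a bench-stable precursor of 15. F7 is then united with 12 under mild base (NaOAc, MeOH/THF, 40 °C; sulfinate elimination and conjugate Friedel–Crafts addition, the established sulfone/Mannich-base route to methylene-bridged acylphloroglucinols), returning to the route at 16.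

**Further compounds**

F1 | step 7 | racemic 5-hydroxy-2,6-dimethyl-4-(2-methylpropanoyl)-4-(3-methylbut-2-en-1-yl)-2-(phenylselanyl)cyclohex-5-ene-1,3-dione | CC1([Se]c2ccccc2)C(=O)C(CC=C(C)C)(C(=O)C(C)C)C(O)=C(C)C1=O
F2 | step 7 | 1-phenylethylammonium salt of the (4R)-selenide 13 (one amine enantiomer, its stereochemistry not shown) | CC1([Se]c2ccccc2)C(=O)[C@@](CC=C(C)C)(C(=O)C(C)C)C([O-])=C(C)C1=O.CC([NH3+])c1ccccc1
F3 | step 5 | 1-[2,6-dihydroxy-3,5-dimethyl-4-(prop-2-en-1-yloxy)phenyl]-2-methylpropan-1-one | CC(C)C(=O)c1c(O)c(C)c(OCC=C)c(C)c1O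
F4 | step 5 | 1-[2,6-bis(tert-butyldimethylsilyloxy)-3,5-dimethyl-4-(prop-2-en-1-yloxy)phenyl]-2-methylpropan-1-one | CC(C)C(=O)c1c(O[Si](C)(C)C(C)(C)C)c(C)c(OCC=C)c(C)c1O[Si](C)(C)C(C)(C)C
F5 | step 5 | racemic 3,5-bis(tert-butyldimethylsilyloxy)-2,6-dimethyl-4-(2-methylpropanoyl)-6-(prop-2-en-1-yl)cyclohexa-2,4-dien-1-one | CC(C)C(=O)C1=C(O[Si](C)(C)C(C)(C)C)C(C)(CC=C)C(=O)C(C)=C1O[Si](C)(C)C(C)(C)C
F6 | step 5 | 3,5-bis(tert-butyldimethylsilyloxy)-2,6-dimethyl-4-(2-methylpropanoyl)-4-(prop-2-en-1-yl)cyclohexa-2,5-dien-1-one | CC(C)C(=O)C1(CC=C)C(O[Si](C)(C)C(C)(C)C)=C(C)C(=O)C(C)=C1O[Si](C)(C)C(C)(C)C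
F7 | step 8 | (4S)-3,5-dihydroxy-6-methyl-2-[(4-methylphenyl)sulfonylmethyl]-4-(2-methylpropanoyl)-4-(3-methylbut-2-en-1-yl)cyclohexa-2,5-dien-1-one | Cc1ccc(cc1)S(=O)(=O)CC1=C(O)[C@@](CC=C(C)C)(C(=O)C(C)C)C(O)=C(C)C1=O
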